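**Retrosynthetic overview**
1. Target ⇒ twofold Suzuki–Miyaura coupling at C10–C11 and C10′–C11′: two sulfated C14 dienyl iodides (ring C1–C6 plus C7–C10) and one C12 pentaenyl bis(pinacol boronate) (C11–C11′).
2. Feature used: each sulfate sits on C4 of a saturated cyclohexane ring, and the sp3 carbons C5 and C6 separate it from the C7–C7′ nonaene. Sulfation and every acidic, fluoride or oxidising step can therefore be finished on the C14 diene before the nonaene exists.
3. Dienyl iodide ⇒ terminal enyne (methylalumination–iodination) ⇒ E-alkenyl iodide (Sonogashira) ⇒ ring aldehyde (Takai); 3-O-TBS and 4-O-TES keep the two oxygens apart.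
4. Rings: none is formed in the route. Both cyclohexanes come from safranal by C3=C4 cis-dihydroxylation, kinetic resolution through enantioselective O3 silylation, O4-directed hydrogenation of C5=C6 and epimerisation at C6.
5. Bis(boronate) ⇒ 2,7-dimethylocta-2,4,6-trienedial by twofold boron olefination.

Key step: step 14

Remark on numbering: ring carbons carry the carotenoid numbers of the target (C1 = CMe2, C2 = CH2, C3 = CH–O next to C2, C4 = CH–O next to C5, C5 = C–CH3, C6 = carbon bearing C7); all locants and CIP descriptors in the names use this numbering.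
Remark on salts: the sulfate monoesters are made and handled as salts (Bu4N+ for 14 and 15, Na+ for the target); their SMILES are written in the hydrogen sulfate form used for the target.
Remark on the resolution: the silylation catalyst of step 2 is used in the antipode that silylates the (3R,4S)-diol of racemate 2; which antipode that is has to be fixed in a test run, both being accessible from tert-leucine of either configuration.

**Step 1**
Reactants: 1 safranal (2,6,6-trimethylcyclohexa-1,3-diene-1-carbaldehyde)
Product: 2 racemic cis-3,4-dihydroxy-β-cyclocitral (C5=C6 enal with C7 = CHO; 3-OH and 4-OH cis)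
Conditions: K2OsO4·2H2O (2 mol%), NMO, acetone/H2O 4:1, 0 °C to rt; Na2SO3 work-up
Reagents that add atoms: N-methylmorpholine N-oxide, C[N+]1([O-])CCOCC1; water, O
Why: Upjohn dihydroxylation, in which OsO4 adds suprafacially to the electron-richer, disubstituted C3=C4 bond while the tetrasubstituted C5=C6 bond is deactivated by the formyl group, so the cis-3,4-diol should form as a racemate.

**Step 2**
Reactants: 2 racemic cis-3,4-dihydroxy-β-cyclocitral
Product: 3 (3R,4S)-3-O-TBS-3,4-dihydroxy-β-cyclocitral (4-OH free)
Conditions: TBSCl, iPr2NEt, chiral imidazole amino-amide silylation catalyst ((S)-N-[(R)-3,3-dimethylbutan-2-yl]-3,3-dimethyl-2-{[(1-methylimidazol-2-yl)methyl]amino}butanamide or its enantiomer, 20 mol%), THF, −40 °C, stopped near half conversion; chromatography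
Reagents that add atoms: tert-butyldimethylsilyl chloride, CC(C)(C)[Si](C)(C)Cl
Why: Kinetic resolution by catalytic enantioselective silylation of a syn-1,2-diol, in which the hydrogen-bonding catalyst delivers the silyl group to the less hindered O3 of one enantiomer only, so the (3R,4S) antipode is removed as its O3 ether (the (3S,4R)-diol stays unsilylated) and the absolute configuration of C3 and C4 is fixed here.

**Step 3**
Reactants: 3 (3R,4S)-3-O-TBS-3,4-dihydroxy-β-cyclocitral
Product: 4 (3R,4S,5R,6S)-3-O-TBS-3,4-dihydroxy-5,6-dihydro-β-cyclocitral (saturated ring; 5-CH3 trans to O4; CHO cis to 5-CH3)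
Conditions: H2 (50 bar), [Ir(cod)(PCy3)(py)]PF6 (5 mol%, in portions), CH2Cl2, rt
Reagents that add atoms: none
Why: Hydroxyl-directed homogeneous hydrogenation, in which the cationic iridium catalyst binds the pseudoaxial C4–OH and transfers both hydrogens to C5=C6 on the face of O4 (the other face carries the pseudoaxial C1 methyl), which sets C5 with its methyl trans to O4 and leaves the formyl group cis to that methyl for correction in step 5.

**Step 4**
Reactants: 4 (3R,4S,5R,6S)-3-O-TBS-3,4-dihydroxy-5,6-dihydro-β-cyclocitral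
Product: 5 (3R,4S,5R,6S)-3-O-TBS-4-O-TES ring aldehyde (CHO cis to 5-CH3)
Conditions: TESOTf, 2,6-lutidine, CH2Cl2, −78 °C
Reagents that add atoms: triethylsilyl trifluoromethanesulfonate, CC[Si](CC)(CC)OS(=O)(=O)C(F)(F)F
Why: Silyl triflate protection of a hindered secondary alcohol; capping O4 before any basic step excludes 1,2-migration of the TBS group from O3 to O4 and keeps the two oxygens distinguishable for the later sulfation.

**Step 5**
Reactants: 5 (3R,4S,5R,6S)-3-O-TBS-4-O-TES ring aldehyde
Product: 6 (3R,4S,5R,6R)-3-O-TBS-4-O-TES ring aldehyde (CHO trans to 5-CH3)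
Conditions: DBU (0.3 equiv), CH2Cl2, rt, to equilibrium; chromatography, recovered 5 recycled
Reagents that add atoms: none
Why: Base-catalysed epimerisation through the enolate under thermodynamic control, in which C6 is the only acidic stereocentre and the 5,6-trans aldehyde with the C4, C5 and C6 substituents all equatorial should be favoured, as in the parent 2,2,6-trimethylcyclohexanecarbaldehyde, which sets C6.

**Step 6**
Reactants: 6 (3R,4S,5R,6R)-3-O-TBS-4-O-TES ring aldehyde
Product: 7 (7E)-alkenyl iodide C6–CH=CHI (3-O-TBS, 4-O-TES; ring unchanged, C6 becomes S by the CIP rules only because of the iodine)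
Conditions: CrCl2 (8 equiv), CHI3 (3 equiv), THF/1,4-dioxane 1:6, rt, dark
Reagents that add atoms: iodoform, IC(I)I
Why: Takai olefination, in which the geminal dichromium species formed from iodoform and divalent chromium adds to the aldehyde and eliminates to the E-alkenyl iodide under non-basic conditions, so C6 is not epimerised.

**Step 7**
Reactants: 7 (7E)-alkenyl iodide; 8 ethynyltrimethylsilane
Product: 9 (7E)-enyne C6–CH=CH–C≡C–SiMe3 (3-O-TBS, 4-O-TES)
Conditions: PdCl2(PPh3)2 (5 mol%), CuI (10 mol%), Et3N, THF, rt
Reagents that add atoms: none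
Why: Sonogashira coupling of an alkenyl iodide with a terminal alkyne proceeds with retention of the E geometry at C7=C8 under mild amine conditions that leave both silyl ethers intact.

**Step 8**
Reactants: 9 (7E)-enyne with C-SiMe3
Product: 10 (7E)-terminal enyne C6–CH=CH–C≡CH (3-O-TBS, 4-O-TES)
Conditions: K2CO3, MeOH/THF, rt
Reagents that add atoms: none
Why: Methanolysis of the C(sp)–Si bond by methoxide (protiodesilylation) is much faster than cleavage of the secondary TES and TBS ethers.

**Step 9**
Reactants: 10 (7E)-terminal enyne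
Product: 12 (7E,9E)-dienyl iodide C6–CH=CH–C(CH3)=CHI (3-O-TBS; 4-O-TES), via alkenyl(dimethyl)alane 11 (not isolated)
Conditions: Me3Al (3 equiv), Cp2ZrCl2 (0.5 equiv), CH2Cl2, 0 °C to rt; then I2, THF, −30 °C, dark
Reagents that add atoms: trimethylaluminium, C[Al](C)C; iodine, [I][I]
Why: Negishi zirconium-catalysed carboalumination adds methyl and aluminium syn across the terminal alkyne with methyl on the internal carbon C9, and iodinolysis of the C10–Al bond occurs with retention to give the (9E)-iodide.

**Step 10**
Reactants: 12 (7E,9E)-dienyl iodide (3-O-TBS, 4-O-TES)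
Product: 13 (7E,9E)-dienyl iodide with free 4-OH (3-O-TBS)
Conditions: PPTS (0.2 equiv), MeOH/CH2Cl2 1:1, 0 °C, dark
Reagents that add atoms: none
Why: Acid-catalysed methanolysis distinguishes the silyl ethers by size, the triethylsilyl ether being cleaved far faster than the tert-butyldimethylsilyl ether, and no base is present that could move the TBS group.

**Step 11**
Reactants: 13 (7E,9E)-dienyl iodide with free 4-OH
Product: 14 (7E,9E)-dienyl iodide 4-O-sulfate (3-O-TBS), tetrabutylammonium salt
Conditions: SO3·pyridine (5 equiv), pyridine, rt; then Bu4NHSO4, aq NaHCO3, extraction into CH2Cl2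
Reagents that add atoms: sulfur trioxide–pyridine complex, O=S(=O)=O.c1ccncc1 (tetrabutylammonium hydrogen sulfate, CCCC[N+](CCCC)(CCCC)CCCC.OS(=O)(=O)[O-], supplies only the counter-ion of the salt as handled)
Why: O-Sulfation with the SO3·pyridine complex meets a single free hydroxyl, the equatorial C4–OH, while the diene and the alkenyl iodide do not react with this mild SO3 donor, and ion pairing with Bu4N+ makes the monoester soluble in organic solvents.

**Step 12**
Reactants: 14 dienyl iodide 4-O-sulfate (3-O-TBS), tetrabutylammonium salt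
Product: 15 sulfated C14 dienyl iodide: (3R,4S,5R,6R)-3-hydroxy-6-[(1E,3E)-4-iodo-3-methylbuta-1,3-dienyl]-1,1,5-trimethylcyclohexan-4-yl sulfate, tetrabutylammonium salt
Conditions: Bu4NF (3 equiv), THF, rt to 40 °C, dark
Reagents that add atoms: none
Why: Fluoride-mediated desilylation, in which fluoride attacks silicon whereas the alkyl sulfate monoanion is inert to fluoride and the iodide has no hydrogen on C9 for elimination.

**Step 13**
Reactants: 16 (2E,4E,6E)-2,7-dimethylocta-2,4,6-trienedial; 17 2-(dichloromethyl)-4,4,5,5-tetramethyl-1,3,2-dioxaborolane (4 equiv)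
Product: 19 2,2′-[(1E,3E,5E,7E,9E)-3,8-dimethyldeca-1,3,5,7,9-pentaene-1,10-diyl]bis(4,4,5,5-tetramethyl-1,3,2-dioxaborolane) (C12 pentaene; C11–C11′ of the target), via boronate aldehyde 18 (not isolated)
Conditions: CrCl2 (16 equiv), LiI (8 equiv), THF, rt, dark
Reagents that add atoms: none
Why: Takai–Utimoto boron olefination, in which the geminal dichromium species from the dichloromethylboronate and divalent chromium converts each aldehyde into an E-alkenyl pinacol boronate without touching the existing trisubstituted alkenes.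

**Step 14**
Reactants: 15 sulfated C14 dienyl iodide, tetrabutylammonium salt (2.4 equiv); 19 C12 pentaenyl bis(pinacol boronate)
Product: 21 target disulfate (3R,4S,5R,6R,3′R,4′S,5′R,6′R; isolated as the disodium salt), via monocoupled heptaenyl boronate 20 (not isolated)
Conditions: Pd(PPh3)4 (10 mol%), 3 M aq K3PO4 (6 equiv), THF/DMF, 40 °C, argon, dark; then Dowex 50W (Na+ form) and C18 reversed-phase chromatography (MeOH/H2O), dark
Reagents that add atoms: none
Why: Zerovalent palladium adds oxidatively to the C10–I bond of 15 with retention, the phosphate-activated alkenylboronate end of 19 transmetalates and reductive elimination forms C10–C11, after which the monocoupled boronate 20 repeats the cycle to form C10′–C11′. The closest known reaction type is the twofold Suzuki–Miyaura coupling of polyenyl bis(pinacol boronates) with alkenyl iodides used for carotenoid-type polyenes; only the remote sulfate monoester on the iodide is new to the substrate. No ring is closed and no stereocentre is created, the eight ring stereocentres being carried in unchanged from 15. The step needs retention of the E geometry at C9=C10 and C11=C12 and complete twofold coupling: both elementary steps are stereoretentive, both partners are E-configured and unhindered at the reacting carbons, and the excess of 15 should drive 20 on to 21. The alkyl sulfate monoanion is neither a leaving group nor a ligand for palladium under aqueous phosphate and the free C3 hydroxyl is inert, so no protecting group is needed. Because the C7–C7′ nonaene first exists in this step, it meets no acid, no fluoride and no oxidant.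

**Compound list**
1 | safranal | CC1=C(C=O)C(C)(C)CC=C1 | starting material
2 | racemic cis-3,4-dihydroxy-β-cyclocitral (one enantiomer drawn) | O=CC1=C(C)[C@H](O)[C@H](O)CC1(C)C | intermediate
3 | (3R,4S)-3-O-TBS-3,4-dihydroxy-β-cyclocitral | O=CC1=C(C)[C@H](O)[C@H](O[Si](C)(C)C(C)(C)C)CC1(C)C | intermediate
4 | (3R,4S,5R,6S)-3-O-TBS-4-hydroxy saturated ring aldehyde, CHO cis to 5-CH3 | O=C[C@H]1[C@@H](C)[C@H](O)[C@H](O[Si](C)(C)C(C)(C)C)CC1(C)C | intermediate
5 | (3R,4S,5R,6S)-3-O-TBS-4-O-TES ring aldehyde, CHO cis to 5-CH3 | O=C[C@H]1[C@@H](C)[C@H](O[Si](CC)(CC)CC)[C@H](O[Si](C)(C)C(C)(C)C)CC1(C)C | intermediate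
6 | (3R,4S,5R,6R)-3-O-TBS-4-O-TES ring aldehyde, CHO trans to 5-CH3 | O=C[C@@H]1[C@@H](C)[C@H](O[Si](CC)(CC)CC)[C@H](O[Si](C)(C)C(C)(C)C)CC1(C)C | intermediate
7 | (7E)-alkenyl iodide (3-O-TBS, 4-O-TES) | I/C=C/[C@@H]1[C@@H](C)[C@H](O[Si](CC)(CC)CC)[C@H](O[Si](C)(C)C(C)(C)C)CC1(C)C | intermediate
8 | ethynyltrimethylsilane | C#C[Si](C)(C)C | starting material
9 | (7E)-trimethylsilyl enyne (3-O-TBS, 4-O-TES) | C[Si](C)(C)C#C/C=C/[C@@H]1[C@@H](C)[C@H](O[Si](CC)(CC)CC)[C@H](O[Si](C)(C)C(C)(C)C)CC1(C)C | intermediate
10 | (7E)-terminal enyne (3-O-TBS, 4-O-TES) | C#C/C=C/[C@@H]1[C@@H](C)[C@H](O[Si](CC)(CC)CC)[C@H](O[Si](C)(C)C(C)(C)C)CC1(C)C | intermediate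
11 | (7E,9E)-dienyl(dimethyl)alane (not isolated) | C[Al](C)/C=C(C)/C=C/[C@@H]1[C@@H](C)[C@H](O[Si](CC)(CC)CC)[C@H](O[Si](C)(C)C(C)(C)C)CC1(C)C | intermediate
12 | (7E,9E)-dienyl iodide (3-O-TBS, 4-O-TES) | I/C=C(C)/C=C/[C@@H]1[C@@H](C)[C@H](O[Si](CC)(CC)CC)[C@H](O[Si](C)(C)C(C)(C)C)CC1(C)C | intermediate
13 | (7E,9E)-dienyl iodide, 4-OH free (3-O-TBS) | I/C=C(C)/C=C/[C@@H]1[C@@H](C)[C@H](O)[C@H](O[Si](C)(C)C(C)(C)C)CC1(C)C | intermediate
14 | (7E,9E)-dienyl iodide 4-O-sulfate (3-O-TBS), Bu4N+ salt, drawn as the acid | I/C=C(C)/C=C/[C@@H]1[C@@H](C)[C@H](OS(=O)(=O)O)[C@H](O[Si](C)(C)C(C)(C)C)CC1(C)C | intermediate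
15 | sulfated C14 dienyl iodide (3-OH free), Bu4N+ salt, drawn as the acid | I/C=C(C)/C=C/[C@@H]1[C@@H](C)[C@H](OS(=O)(=O)O)[C@H](O)CC1(C)C | intermediate
16 | (2E,4E,6E)-2,7-dimethylocta-2,4,6-trienedial | O=C/C(C)=C/C=C/C=C(C)/C=O | starting material
17 | 2-(dichloromethyl)-4,4,5,5-tetramethyl-1,3,2-dioxaborolane | ClC(Cl)B1OC(C)(C)C(C)(C)O1 | starting material
18 | monoboronate aldehyde (not isolated) | CC1(C)OB(/C=C/C(C)=C/C=C/C=C(C)/C=O)OC1(C)C | intermediate
19 | C12 pentaene-1,10-diyl bis(pinacol boronate) | CC1(C)OB(/C=C/C(C)=C/C=C/C=C(C)/C=C/B2OC(C)(C)C(C)(C)O2)OC1(C)C | intermediate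
20 | monocoupled heptaenyl pinacol boronate (not isolated), drawn as the acid | CC(/C=C/C=C(C)/C=C/[C@@H]1[C@@H](C)[C@H](OS(=O)(=O)O)[C@H](O)CC1(C)C)=C\C=C\C=C(C)\C=C\B1OC(C)(C)C(C)(C)O1 | intermediate
21 | CNP0202532.2, isolated as the disodium salt, drawn as the acid | CC(/C=C/C=C(C)/C=C/[C@@H]1[C@@H](C)[C@H](OS(=O)(=O)O)[C@H](O)CC1(C)C)=C\C=C\C=C(C)\C=C\C=C(C)\C=C\[C@@H]1[C@@H](C)[C@H](OS(=O)(=O)O)[C@H](O)CC1(C)C | target

**Step count**
Total: 14 steps. Longest linear sequence: 13 steps (steps 1–12 and 14); step 13 makes the bis(boronate) in one step.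

**Steps most likely to fail**

Step 14. The second coupling may be slow and incomplete while the polyenyl boronate is lost by protodeboronation in the basic aqueous medium, because the anionic iodide and the lipophilic boronate sit in different phases. The fallback sets out from 13, the neutral iodide with free 4-OH and 3-O-TBS. Twofold Suzuki–Miyaura coupling of 13 with 19 (Pd(PPh3)4, aq K3PO4, THF) should give the nonaene 4,4′-diol 3,3′-bis-TBS ether F1. SO3·pyridine in pyridine, a non-acidic reagent, then sulfates both C4 hydroxyls to the bis-TBS disulfate F2, and Bu4NF in THF removes the two silyl groups, which brings the route back at 21.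

Step 3. Addition to the tetrasubstituted, formyl-conjugated alkene may be sluggish and the catalyst may be lost through aldehyde binding, so that undirected reduction competes and the facial selectivity at C5 erodes. The fallback sets out from 3. NaBH4 with CeCl3·7H2O in MeOH reduces the aldehyde to the allylic alcohol F3. This electron-rich tetrasubstituted allylic alcohol is hydrogenated with the same iridium complex under direction of the C4 hydroxyl to the saturated cis-5,6 diol F4. TEMPO with PhI(OAc)2 in CH2Cl2 oxidises only the primary alcohol and returns the route at 4.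

Step 2. The selectivity factor of the silylation may be too low, or some silylation may occur at O4, so that 3 is not obtained enantiopure. The fallback sets out from 2. Burkholderia cepacia lipase with vinyl acetate in tBuOMe should acetylate O3 of the (3R)-enantiomer (the CH(OH) side acting as the large group) to give the (3R,4S)-3-O-acetate F5, which is separated from the unreacted (3S,4R)-diol. K2CO3 in MeOH then gives the enantiopure (3R,4S)-diol F6, and TBSCl with imidazole in DMF silylates the less hindered O3 and rejoins the route at 3. If the enzyme preferred the other antipode, the unreacted diol would be F6 and would be silylated directly.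

**Further compounds**
F1 | step 14 | nonaene 4,4′-diol 3,3′-bis-TBS ether | CC(/C=C/C=C(C)/C=C/[C@@H]1[C@@H](C)[C@H](O)[C@H](O[Si](C)(C)C(C)(C)C)CC1(C)C)=C\C=C\C=C(C)\C=C\C=C(C)\C=C\[C@@H]1[C@@H](C)[C@H](O)[C@H](O[Si](C)(C)C(C)(C)C)CC1(C)C
F2 | step 14 | nonaene 4,4′-disulfate 3,3′-bis-TBS ether (Bu4N+ salt, drawn as the acid) | CC(/C=C/C=C(C)/C=C/[C@@H]1[C@@H](C)[C@H](OS(=O)(=O)O)[C@H](O[Si](C)(C)C(C)(C)C)CC1(C)C)=C\C=C\C=C(C)\C=C\C=C(C)\C=C\[C@@H]1[C@@H](C)[C@H](OS(=O)(=O)O)[C@H](O[Si](C)(C)C(C)(C)C)CC1(C)C
F3 | step 3 | (3R,4S)-3-O-TBS allylic alcohol (C7 = CH2OH, C5=C6) | OCC1=C(C)[C@H](O)[C@H](O[Si](C)(C)C(C)(C)C)CC1(C)C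
F4 | step 3 | saturated 4,7-diol, 3-O-TBS, CH2OH cis to 5-CH3 | OC[C@H]1[C@@H](C)[C@H](O)[C@H](O[Si](C)(C)C(C)(C)C)CC1(C)C
F5 | step 2 | (3R,4S)-3-O-acetyl-3,4-dihydroxy-β-cyclocitral | O=CC1=C(C)[C@H](O)[C@H](OC(C)=O)CC1(C)C
F6 | step 2 | (3R,4S)-3,4-dihydroxy-β-cyclocitral, single enantiomer | O=CC1=C(C)[C@H](O)[C@H](O)CC1(C)C
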